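PGF1α is cut at the C11–C12 bond of its cyclopentane ring (C8–C12, prostanoid numbering). C11 is a carbinol carbon next to C12, whose exocyclic neighbour C13 can carry a sulfonyl group, so the bond is made by adding a C11 ketyl to C12 of a C12=C13 vinyl sulfone. In one SmI2-mediated operation the acyclic aldehyde closes the ring and sets C11 and C12 relative to the C8/C9 pair, which comes from an anti-selective asymmetric allylboration. The precursor is a C1–C13 chain: C11 aldehyde, C9 silyl ether, C1–C7 ester chain on C8 and (E)-C12=C13 phenyl sulfone. The sulfone left on C13 then builds the C13=C14 alkene by Julia–Lythgoe olefination.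

Key step: step 10

Remark: positions are quoted in prostanoid numbering; TBS = tert-butyldimethylsilyl, PMB = 4-methoxybenzyl, pin = pinacolato; (S)-oct-1-en-3-ol is taken as a purchasable single enantiomer.

**Step 1**
Reactants: 1 methyl 8-oxooctanoate; 2 vinylmagnesium bromide
Product: 3 methyl 8-hydroxydec-9-enoate (racemic)
Conditions: 2 (1.05 equiv), THF, −78 °C; then sat. aq. NH4Cl
Reagents that add atoms: none
Why: Grignard addition, in which the aldehyde reacts far faster than the methyl ester at −78 °C; the carbinol stereocentre is erased in step 2, so the racemate suffices.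

**Step 2**
Reactants: 3 methyl 8-hydroxydec-9-enoate
Product: 4 methyl (8E)-10-(4,4,5,5-tetramethyl-1,3,2-dioxaborolan-2-yl)dec-8-enoate
Conditions: B2pin2 (1.2 equiv), [Pd(MeCN)4](BF4)2 (5 mol%), DMSO/MeOH 1:1, 40 °C
Reagents that add atoms: bis(pinacolato)diboron, CC1(C)OB(OC1(C)C)B1OC(C)(C)C(C)(C)O1
Why: Palladium-catalysed allylic C–OH borylation through an η3-allylpalladium intermediate that is borylated at its unhindered terminus, so the linear (E)-allylboronate is expected and the ester is untouched.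

**Step 3**
Reactants: 5 propane-1,3-diol
Product: 6 3-(4-methoxybenzyloxy)propan-1-ol
Conditions: 5 (3 equiv), NaH (1 equiv), THF, 0 °C; PMBCl (1 equiv), Bu4NI (cat.), 0 °C → rt
Reagents that add atoms: 4-methoxybenzyl chloride, COc1ccc(CCl)cc1
Why: Williamson ether synthesis, with the cheap diol in excess to suppress double alkylation.

**Step 4**
Reactants: 6 3-(4-methoxybenzyloxy)propan-1-ol
Product: 7 3-(4-methoxybenzyloxy)propanal
Conditions: TEMPO (10 mol%), PhI(OAc)2 (1.1 equiv), CH2Cl2, rt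
Reagents that add atoms: none
Why: TEMPO/PhI(OAc)2 oxidation stops at the aldehyde and leaves the electron-rich benzyl ether alone.

**Step 5**
Reactants: 4 methyl (8E)-10-(pinB)dec-8-enoate; 7 3-(4-methoxybenzyloxy)propanal
Product: 9 methyl (8R)-8-[(1S)-1-hydroxy-3-(4-methoxybenzyloxy)propyl]dec-9-enoate, via O-pinacolboryl borate ester 8 (not isolated)
Conditions: (R)-TRIP [(R)-3,3'-bis(2,4,6-triisopropylphenyl)-1,1'-binaphthyl-2,2'-diyl hydrogen phosphate] (5 mol%), 4 Å MS, toluene, −30 °C; then aq. NaHCO3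
Reagents that add atoms: none
Why: Chiral-phosphoric-acid-catalysed allylboration through a closed Zimmerman–Traxler chair, in which the (E)-geometry of 4 gives the anti C8/C9 relationship and the (R)-acid should expose the Re face of 7, setting 9S and with it 8R.

**Step 6**
Reactants: 9 methyl (8R)-8-[(1S)-1-hydroxy-3-(4-methoxybenzyloxy)propyl]dec-9-enoate
Product: 10 methyl (8R)-8-[(1S)-1-(TBS-oxy)-3-(4-methoxybenzyloxy)propyl]dec-9-enoate
Conditions: TBSOTf, 2,6-lutidine, CH2Cl2, −78 → 0 °C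
Reagents that add atoms: tert-butyldimethylsilyl trifluoromethanesulfonate, CC(C)(C)[Si](C)(C)OS(=O)(=O)C(F)(F)F
Why: Silylation of a hindered secondary alcohol with the silyl triflate, to which the PMB ether, the ester and the alkene are inert.

**Step 7**
Reactants: 10 methyl (8R)-8-[(1S)-1-(TBS-oxy)-3-(4-methoxybenzyloxy)propyl]dec-9-enoate; 11 phenyl vinyl sulfone
Product: 12 methyl (8R,9E)-8-[(1S)-1-(TBS-oxy)-3-(4-methoxybenzyloxy)propyl]-10-(phenylsulfonyl)dec-9-enoate
Conditions: 11 (3 equiv), second-generation Hoveyda–Grubbs catalyst RuCl2(H2IMes)(=CH-C6H4-2-OiPr) (10 mol% in two portions), CH2Cl2, 40 °C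
Reagents that add atoms: none
Why: Olefin cross-metathesis of a terminal alkene with an electron-poor vinyl sulfone that does not homodimerise, driven by loss of ethene and expected to give the (E)-vinyl sulfone.

**Step 8**
Reactants: 12 methyl (8R,9E)-8-[(1S)-1-(TBS-oxy)-3-(4-methoxybenzyloxy)propyl]-10-(phenylsulfonyl)dec-9-enoate
Product: 13 methyl (8R,9E)-8-[(1S)-1-(TBS-oxy)-3-hydroxypropyl]-10-(phenylsulfonyl)dec-9-enoate
Conditions: DDQ (1.3 equiv), CH2Cl2/pH 7 phosphate buffer 10:1, 0 °C → rt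
Reagents that add atoms: none
Why: Oxidative PMB cleavage by DDQ, a neutral method chosen so that the vinyl sulfone with its acidic allylic C8–H never meets base.

**Step 9**
Reactants: 13 methyl (8R,9E)-8-[(1S)-1-(TBS-oxy)-3-hydroxypropyl]-10-(phenylsulfonyl)dec-9-enoate
Product: 14 methyl (8R,9E)-8-[(1S)-1-(TBS-oxy)-3-oxopropyl]-10-(phenylsulfonyl)dec-9-enoate
Conditions: Dess–Martin periodinane, NaHCO3, CH2Cl2, 0 °C → rt
Reagents that add atoms: none
Why: Dess–Martin oxidation under bicarbonate buffering should give the β-silyloxy aldehyde without β-elimination or epimerisation at C8; 14 is used at once.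

**Step 10**
Reactants: 14 methyl (8R,9E)-8-[(1S)-1-(TBS-oxy)-3-oxopropyl]-10-(phenylsulfonyl)dec-9-enoate
Product: 15 methyl 7-[(1R,2R,3R,5S)-5-(TBS-oxy)-3-hydroxy-2-(phenylsulfonylmethyl)cyclopentyl]heptanoate
Conditions: SmI2 (2.5 equiv, 0.1 M in THF), MeOH (5 equiv), THF, −78 → −40 °C; then aq. NH4Cl
Reagents that add atoms: none
Why: SmI2 transfers one electron to the C11 aldehyde, the samarium ketyl adds to C12 (the β-carbon of the (E)-vinyl sulfone), and the α-sulfonyl radical at C13 is reduced by a second SmI2 and protonated by MeOH. The closest known reaction type is the SmI2 ketyl–olefin cyclisation of aldehydes onto acrylates and onto β-alkoxyvinyl sulfones. The cyclopentane ring C8–C12 closes by 5-exo-trig attack. C12 should be set trans to C8 because the ester chain on the allylic carbon C8 sits pseudo-equatorial in the chair-like transition state while the smaller silyloxy group on C9 takes the axial site; C11 should be set by the O–Sm group turning away from the electron-poor alkene, which places O11 trans to C13 and therefore cis to O9. The step needs reduction of the aldehyde in preference to the vinyl sulfone and the ester, which inner-sphere electron transfer to the samarium-bound carbonyl oxygen secures as long as HMPA is left out, and ring closure faster than simple reduction or pinacol coupling, which the short tether and the strongly electron-poor acceptor secure.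

**Step 11**
Reactants: 15 methyl 7-[(1R,2R,3R,5S)-5-(TBS-oxy)-3-hydroxy-2-(phenylsulfonylmethyl)cyclopentyl]heptanoate
Product: 16 methyl 7-[(1R,2R,3R,5S)-3,5-bis(TBS-oxy)-2-(phenylsulfonylmethyl)cyclopentyl]heptanoate
Conditions: TBSOTf, 2,6-lutidine, CH2Cl2, 0 °C
Reagents that add atoms: tert-butyldimethylsilyl trifluoromethanesulfonate, CC(C)(C)[Si](C)(C)OS(=O)(=O)C(F)(F)F
Why: Silylation of the new C11 hydroxyl, so that only the acid and the sulfone α-CH2 are acidic in step 15.

**Step 12**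
Reactants: 16 methyl 7-[(1R,2R,3R,5S)-3,5-bis(TBS-oxy)-2-(phenylsulfonylmethyl)cyclopentyl]heptanoate
Product: 17 7-[(1R,2R,3R,5S)-3,5-bis(TBS-oxy)-2-(phenylsulfonylmethyl)cyclopentyl]heptanoic acid
Conditions: LiOH·H2O, THF/MeOH/H2O 3:1:1, rt; then 1 M HCl to pH 4
Reagents that add atoms: lithium hydroxide, [Li+].[OH-]
Why: Saponification now, because the carboxylate shields C1/C2 from the strong base that metalates the sulfone in step 15, which a methyl ester would not survive.

**Step 13**
Reactants: 18 (S)-oct-1-en-3-ol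
Product: 19 (S)-3-(TBS-oxy)oct-1-ene
Conditions: TBSCl, imidazole, DMF, rt
Reagents that add atoms: tert-butyldimethylsilyl chloride, CC(C)(C)[Si](C)(C)Cl
Why: Routine silylation; the stereocentre (C15 of the target) is bought in and not touched.

**Step 14**
Reactants: 19 (S)-3-(TBS-oxy)oct-1-ene
Product: 21 (S)-2-(TBS-oxy)heptanal, via secondary ozonide 20 (not isolated)
Conditions: O3, CH2Cl2, −78 °C; then PPh3, −78 °C → rt
Reagents that add atoms: ozone, [O-][O+]=O
Why: Ozonolysis with reductive work-up cleaves the terminal alkene without touching the stereocentre; 21 is kept cold and used without chromatography to avoid enolisation.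

**Step 15**
Reactants: 17 7-[(1R,2R,3R,5S)-3,5-bis(TBS-oxy)-2-(phenylsulfonylmethyl)cyclopentyl]heptanoic acid; 21 (S)-2-(TBS-oxy)heptanal
Product: 23 7-[(1R,2R,3R,5S)-2-[(3S)-2-acetoxy-3-(TBS-oxy)-1-(phenylsulfonyl)octyl]-3,5-bis(TBS-oxy)cyclopentyl]heptanoic acid (mixture at C13/C14), via dilithium β-alkoxide sulfone adduct 22 (not isolated)
Conditions: LiN(iPr)2 (2.2 equiv), THF, −78 °C; 21 (1.5 equiv), −78 °C; Ac2O (4 equiv), −78 → 0 °C; then sat. aq. NH4Cl
Reagents that add atoms: acetic anhydride, CC(=O)OC(C)=O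
Why: First half of the Julia–Lythgoe olefination: the carboxylate-protected α-sulfonyl carbanion at C13 adds to aldehyde 21 and the alkoxide is acetylated at −78 °C before a silyl shift from O15 can occur; the C13/C14 configurations do not matter.

**Step 16**
Reactants: 23 β-acetoxy sulfone acid
Product: 24 7-[(1R,2R,3R,5S)-3,5-bis(TBS-oxy)-2-[(1E,3S)-3-(TBS-oxy)oct-1-en-1-yl]cyclopentyl]heptanoic acid
Conditions: 6% Na(Hg), Na2HPO4, THF/MeOH 1:3, −20 °C
Reagents that add atoms: none
Why: Second half of the Julia–Lythgoe olefination: reductive cleavage of the C13–S bond and loss of the C14 acetate pass through an intermediate that can equilibrate, so the (E)-alkene flanked by two branched carbons is expected from either diastereomer of 23.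

**Step 17**
Reactants: 24 tris-TBS ether of PGF1α
Product: 25 prostaglandin F1α, 7-[(1R,2R,3R,5S)-3,5-dihydroxy-2-[(1E,3S)-3-hydroxyoct-1-en-1-yl]cyclopentyl]heptanoic acid
Conditions: HF·pyridine, THF/pyridine, 0 °C → rt
Reagents that add atoms: none
Why: Fluoride-mediated cleavage of the three silyl ethers under mildly acidic conditions that leave the allylic C15 alcohol, the (E)-alkene and the acid unchanged.

**Compound list**

1 | methyl 8-oxooctanoate | COC(=O)CCCCCCC=O | starting material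
2 | vinylmagnesium bromide | C=C[Mg]Br | starting material
3 | methyl 8-hydroxydec-9-enoate (racemic) | COC(=O)CCCCCCC(O)C=C | intermediate
4 | methyl (8E)-10-(4,4,5,5-tetramethyl-1,3,2-dioxaborolan-2-yl)dec-8-enoate | COC(=O)CCCCCC/C=C/CB1OC(C)(C)C(C)(C)O1 | intermediate
5 | propane-1,3-diol | OCCCO | starting material
6 | 3-(4-methoxybenzyloxy)propan-1-ol | COc1ccc(COCCCO)cc1 | intermediate
7 | 3-(4-methoxybenzyloxy)propanal | COc1ccc(COCCC=O)cc1 | intermediate
8 | O-pinacolboryl borate ester of 9 | COc1ccc(COCC[C@H](OB2OC(C)(C)C(C)(C)O2)[C@H](CCCCCCC(=O)OC)C=C)cc1 | intermediate (not isolated)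
9 | methyl (8R)-8-[(1S)-1-hydroxy-3-(4-methoxybenzyloxy)propyl]dec-9-enoate | COc1ccc(COCC[C@H](O)[C@H](CCCCCCC(=O)OC)C=C)cc1 | intermediate
10 | methyl (8R)-8-[(1S)-1-(tert-butyldimethylsilyloxy)-3-(4-methoxybenzyloxy)propyl]dec-9-enoate | COc1ccc(COCC[C@H](O[Si](C)(C)C(C)(C)C)[C@H](CCCCCCC(=O)OC)C=C)cc1 | intermediate
11 | phenyl vinyl sulfone | C=CS(=O)(=O)c1ccccc1 | starting material
12 | methyl (8R,9E)-8-[(1S)-1-(tert-butyldimethylsilyloxy)-3-(4-methoxybenzyloxy)propyl]-10-(phenylsulfonyl)dec-9-enoate | COc1ccc(COCC[C@H](O[Si](C)(C)C(C)(C)C)[C@H](CCCCCCC(=O)OC)/C=C/S(=O)(=O)c2ccccc2)cc1 | intermediate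
13 | methyl (8R,9E)-8-[(1S)-1-(tert-butyldimethylsilyloxy)-3-hydroxypropyl]-10-(phenylsulfonyl)dec-9-enoate | OCC[C@H](O[Si](C)(C)C(C)(C)C)[C@H](CCCCCCC(=O)OC)/C=C/S(=O)(=O)c1ccccc1 | intermediate
14 | methyl (8R,9E)-8-[(1S)-1-(tert-butyldimethylsilyloxy)-3-oxopropyl]-10-(phenylsulfonyl)dec-9-enoate | O=CC[C@H](O[Si](C)(C)C(C)(C)C)[C@H](CCCCCCC(=O)OC)/C=C/S(=O)(=O)c1ccccc1 | intermediate
15 | methyl 7-[(1R,2R,3R,5S)-5-(tert-butyldimethylsilyloxy)-3-hydroxy-2-(phenylsulfonylmethyl)cyclopentyl]heptanoate | O=S(=O)(c1ccccc1)C[C@@H]1[C@@H](CCCCCCC(=O)OC)[C@@H](O[Si](C)(C)C(C)(C)C)C[C@H]1O | intermediate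
16 | methyl 7-[(1R,2R,3R,5S)-3,5-bis(tert-butyldimethylsilyloxy)-2-(phenylsulfonylmethyl)cyclopentyl]heptanoate | O=S(=O)(c1ccccc1)C[C@@H]1[C@@H](CCCCCCC(=O)OC)[C@@H](O[Si](C)(C)C(C)(C)C)C[C@H]1O[Si](C)(C)C(C)(C)C | intermediate
17 | 7-[(1R,2R,3R,5S)-3,5-bis(tert-butyldimethylsilyloxy)-2-(phenylsulfonylmethyl)cyclopentyl]heptanoic acid | O=S(=O)(c1ccccc1)C[C@@H]1[C@@H](CCCCCCC(=O)O)[C@@H](O[Si](C)(C)C(C)(C)C)C[C@H]1O[Si](C)(C)C(C)(C)C | intermediate
18 | (S)-oct-1-en-3-ol | CCCCC[C@H](O)C=C | starting material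
19 | (S)-3-(tert-butyldimethylsilyloxy)oct-1-ene | CCCCC[C@H](O[Si](C)(C)C(C)(C)C)C=C | intermediate
20 | 3-[(1S)-1-(tert-butyldimethylsilyloxy)hexyl]-1,2,4-trioxolane (secondary ozonide) | CCCCC[C@H](O[Si](C)(C)C(C)(C)C)C1OCOO1 | intermediate (not isolated)
21 | (S)-2-(tert-butyldimethylsilyloxy)heptanal | CCCCC[C@H](O[Si](C)(C)C(C)(C)C)C=O | intermediate
22 | dilithium salt of the β-hydroxy sulfone adduct of 17 and 21 (mixture at C13/C14) | CCCCC[C@H](O[Si](C)(C)C(C)(C)C)C([O-])C(S(=O)(=O)c1ccccc1)[C@@H]1[C@@H](CCCCCCC(=O)[O-])[C@@H](O[Si](C)(C)C(C)(C)C)C[C@H]1O[Si](C)(C)C(C)(C)C.[Li+].[Li+] | intermediate (not isolated)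
23 | 7-[(1R,2R,3R,5S)-2-[(3S)-2-acetoxy-3-(tert-butyldimethylsilyloxy)-1-(phenylsulfonyl)octyl]-3,5-bis(tert-butyldimethylsilyloxy)cyclopentyl]heptanoic acid (mixture at C13/C14) | CCCCC[C@H](O[Si](C)(C)C(C)(C)C)C(OC(C)=O)C(S(=O)(=O)c1ccccc1)[C@@H]1[C@@H](CCCCCCC(=O)O)[C@@H](O[Si](C)(C)C(C)(C)C)C[C@H]1O[Si](C)(C)C(C)(C)C | intermediate
24 | 7-[(1R,2R,3R,5S)-3,5-bis(tert-butyldimethylsilyloxy)-2-[(1E,3S)-3-(tert-butyldimethylsilyloxy)oct-1-en-1-yl]cyclopentyl]heptanoic acid | CCCCC[C@H](O[Si](C)(C)C(C)(C)C)/C=C/[C@@H]1[C@@H](CCCCCCC(=O)O)[C@@H](O[Si](C)(C)C(C)(C)C)C[C@H]1O[Si](C)(C)C(C)(C)C | intermediate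
25 | prostaglandin F1α | CCCCC[C@H](O)/C=C/[C@@H]1[C@@H](CCCCCCC(=O)O)[C@@H](O)C[C@H]1O | target

**Step count**

Total: 17 steps. Longest linear sequence: 13 steps (1, 2, 5, 6, 7, 8, 9, 10, 11, 12, 15, 16, 17).

**Steps most likely to fail**

Step 10. Electron transfer to the vinyl sulfone or simple reduction of the aldehyde may outrun ring closure, and with a bulky, non-coordinating silyl ether on C9 the facial preference at C11 may be weak. The fallback is a hydroxyl-directed closure of the same bond; it sets out from 13 and comes back at 16. The C9 silyl ether is removed (HF·pyridine, THF) to give the diol methyl (8R,9E)-8-[(1S)-1,3-dihydroxypropyl]-10-(phenylsulfonyl)dec-9-enoate F1. The primary alcohol alone is oxidised (TEMPO, PhI(OAc)2, CH2Cl2) to the β-hydroxy aldehyde methyl (8R,9E)-8-[(1S)-1-hydroxy-3-oxopropyl]-10-(phenylsulfonyl)dec-9-enoate F2. SmI2 in THF/MeOH at −78 °C then closes the ring while trivalent samarium bridges the ketyl oxygen and the free C9 hydroxyl, a chelate possible only with O9 and O11 cis, to give the diol methyl 7-[(1R,2R,3R,5S)-3,5-dihydroxy-2-(phenylsulfonylmethyl)cyclopentyl]heptanoate F3. Double silylation (TBSOTf, 2,6-lutidine) gives 16.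

Step 7. Metathesis at the branched allylic position may stall, with catalyst decay and double-bond migration competing. The fallback replaces metathesis by carbonyl olefination; it sets out from 10 and comes back at 12. The vinyl group is cleaved with OsO4 (cat.), NaIO4 and 2,6-lutidine in dioxane/H2O, through the vicinal diol methyl (8R,9S)-9-(tert-butyldimethylsilyloxy)-8-(1,2-dihydroxyethyl)-11-(4-methoxybenzyloxy)undecanoate F4 formed in the flask, to the aldehyde methyl (8S,9S)-9-(tert-butyldimethylsilyloxy)-8-formyl-11-(4-methoxybenzyloxy)undecanoate F5. Horner–Wadsworth–Emmons olefination with the lithium salt of diethyl (phenylsulfonylmethyl)phosphonate (n-BuLi, THF, −78 °C) should give the (E)-vinyl sulfone 12.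

Step 5. Enantiofacial discrimination by the acid catalyst may be insufficient with an unbranched β-alkoxy aldehyde, or an uncatalysed background reaction may erode it. The fallback replaces catalyst control by resolution; it sets out from 4 and 7 and comes back at 9. The two are combined without catalyst (toluene, rt), which gives through the racemic borate ester (8 and its mirror image) F6 the racemic anti alcohol (9 and its mirror image) F7 by the same closed transition state. Steglich esterification with (S)-2-methoxy-2-phenylacetic acid (DCC, DMAP, CH2Cl2) gives two diastereomeric esters, the (S)-O-methylmandelate of 9 F8 and the (S)-O-methylmandelate of the mirror image of 9 F9, which are separated by chromatography. K2CO3 in MeOH cleaves F8 to 9; the C1 methyl ester is unchanged by methanolysis.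

**Further compounds**

F1 | step 10 | methyl (8R,9E)-8-[(1S)-1,3-dihydroxypropyl]-10-(phenylsulfonyl)dec-9-enoate | OCC[C@H](O)[C@H](CCCCCCC(=O)OC)/C=C/S(=O)(=O)c1ccccc1
F2 | step 10 | methyl (8R,9E)-8-[(1S)-1-hydroxy-3-oxopropyl]-10-(phenylsulfonyl)dec-9-enoate | O=CC[C@H](O)[C@H](CCCCCCC(=O)OC)/C=C/S(=O)(=O)c1ccccc1
F3 | step 10 | methyl 7-[(1R,2R,3R,5S)-3,5-dihydroxy-2-(phenylsulfonylmethyl)cyclopentyl]heptanoate | O=S(=O)(c1ccccc1)C[C@@H]1[C@@H](CCCCCCC(=O)OC)[C@@H](O)C[C@H]1O
F4 | step 7 | methyl (8R,9S)-9-(tert-butyldimethylsilyloxy)-8-(1,2-dihydroxyethyl)-11-(4-methoxybenzyloxy)undecanoate (mixture at the new carbinol) | COc1ccc(COCC[C@H](O[Si](C)(C)C(C)(C)C)[C@H](CCCCCCC(=O)OC)C(O)CO)cc1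
F5 | step 7 | methyl (8S,9S)-9-(tert-butyldimethylsilyloxy)-8-formyl-11-(4-methoxybenzyloxy)undecanoate | COc1ccc(COCC[C@H](O[Si](C)(C)C(C)(C)C)[C@H](CCCCCCC(=O)OC)C=O)cc1
F6 | step 5 | racemic O-pinacolboryl borate ester (8 and its mirror image) | COc1ccc(COCC[C@H](OB2OC(C)(C)C(C)(C)O2)[C@H](CCCCCCC(=O)OC)C=C)cc1.COc1ccc(COCC[C@@H](OB2OC(C)(C)C(C)(C)O2)[C@@H](CCCCCCC(=O)OC)C=C)cc1
F7 | step 5 | racemic anti alcohol (9 and its mirror image) | COc1ccc(COCC[C@H](O)[C@H](CCCCCCC(=O)OC)C=C)cc1.COc1ccc(COCC[C@@H](O)[C@@H](CCCCCCC(=O)OC)C=C)cc1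
F8 | step 5 | methyl (8R)-8-[(1S)-3-(4-methoxybenzyloxy)-1-{[(2S)-2-methoxy-2-phenylacetyl]oxy}propyl]dec-9-enoate | COc1ccc(COCC[C@H](OC(=O)[C@@H](OC)c2ccccc2)[C@H](CCCCCCC(=O)OC)C=C)cc1
F9 | step 5 | methyl (8S)-8-[(1R)-3-(4-methoxybenzyloxy)-1-{[(2S)-2-methoxy-2-phenylacetyl]oxy}propyl]dec-9-enoate | COc1ccc(COCC[C@@H](OC(=O)[C@@H](OC)c2ccccc2)[C@@H](CCCCCCC(=O)OC)C=C)cc1
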